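**Plan**
- Retrosynthesis first puts back an N1-benzyl group and a C=C bond in the arylethyl arm, then cuts the imidazole across C4–C5 and C2–N3.
- Enabling feature: N1–C5(CH3) of the imidazole is the N–Cα unit of alanine, and C2 with the acetoxybutyl chain is an acyl carbon on that nitrogen, so C2–N1–C5 is the dipole of a münchnone (1,3-oxazolium-5-olate). C4 (carrying the ArCH2CH2 arm) and N3 map onto the C=N bond of the N-tosyl imine of 3,4-dimethoxycinnamaldehyde.
- Forward: δ-valerolactone is opened, O-acetylated and turned into the acid chloride (steps 1–3), which acylates N-benzyl-L-alanine (step 4). The imine is made separately (step 5).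
- The imidazole is the only ring formed. It arises in step 6 by cyclodehydration to the dipole and cycloaddition with loss of CO2 and p-toluenesulfinic acid. One hydrogenation (step 7) saturates the arm and removes the benzyl group.
- Stereochemistry: the target is achiral. The alanine centre is erased in the dipole and the E-alkene is reduced at the end, so nothing has to be controlled.

Key step: step 6

Remark: a carbodiimide is used as dehydrating agent in place of an anhydride, so that no acyl donor competes with the imine for the nucleophilic dipole carbon. Either enantiomer of N-benzylalanine would serve.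

**Step 1**
Reactants: 1 δ-valerolactone
Product: 2 sodium 5-hydroxypentanoate
Conditions: NaOH (1.0 equiv), H2O, 70 °C; evaporate, dry under vacuum
Reagents that add atoms: sodium hydroxide, [Na+].[OH-]
Why: Saponification of the lactone by one equivalent of hydroxide is irreversible and gives the open-chain hydroxy carboxylate, which as its sodium salt cannot relactonise (ester hydrolysis).

**Step 2**
Reactants: 2 sodium 5-hydroxypentanoate
Product: 3 5-acetoxypentanoic acid
Conditions: Ac2O, pyridine, cat. DMAP, 0 °C to rt; H2O quench; HCl to pH 2; extraction, then NaHCO3/acid back-extraction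
Reagents that add atoms: acetic anhydride, CC(=O)OC(C)=O
Why: DMAP-catalysed esterification caps the primary hydroxyl before the acid is set free, so that acidification should give the acetoxy acid and not the lactone, any mixed anhydride at the carboxyl end being hydrolysed in the quench.

**Step 3**
Reactants: 3 5-acetoxypentanoic acid
Product: 4 5-acetoxypentanoyl chloride
Conditions: (COCl)2, cat. DMF, CH2Cl2, 0 °C to rt; evaporate, use crude
Reagents that add atoms: oxalyl chloride, O=C(Cl)C(=O)Cl
Why: Acid chloride formation through the Vilsmeier-type chloroiminium species runs cold and without added acid or base, which leaves the primary acetate untouched and gives only gaseous by-products.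

**Step 4**
Reactants: 5 N-benzyl-L-alanine; 4 5-acetoxypentanoyl chloride
Product: 8 N-(5-acetoxypentanoyl)-N-benzyl-L-alanine, via trimethylsilyl N-benzyl-L-alaninate 6 (not isolated), via trimethylsilyl ester of the amido acid 7 (not isolated)
Conditions: TMSCl (1.2 equiv), iPr2NEt (2.5 equiv), CH2Cl2, reflux; then 4, 0 °C to rt; 1 M aq. HCl work-up
Reagents that add atoms: none
Why: Transient silylation brings the zwitterionic amino acid into solution as its silyl ester and frees the secondary amine for N-acylation by the acid chloride under anhydrous conditions that spare the acetate (amide formation from an amine and an acid chloride), the silyl ester being hydrolysed in the work-up.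

**Step 5**
Reactants: 9 (E)-3,4-dimethoxycinnamaldehyde; 10 p-toluenesulfonamide
Product: 11 N-[(1E,2E)-3-(3,4-dimethoxyphenyl)prop-2-en-1-ylidene]-4-methylbenzenesulfonamide
Conditions: cat. BF3·OEt2, toluene, reflux, Dean–Stark trap; crystallise
Reagents that add atoms: none
Why: Lewis-acid-catalysed dehydrative condensation of a non-enolisable aldehyde with a primary sulfonamide, driven by azeotropic removal of water, should give the conjugated N-sulfonyl aldimine as its more stable E,E isomer (imine condensation).

**Step 6**
Reactants: 8 N-(5-acetoxypentanoyl)-N-benzyl-L-alanine; 11 N-tosyl imine of 3,4-dimethoxycinnamaldehyde (1.5 equiv)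
Product: 14 4-{1-benzyl-4-[(E)-2-(3,4-dimethoxyphenyl)ethenyl]-5-methyl-1H-imidazol-2-yl}butyl acetate, via münchnone 12 (not isolated), via bicyclic cycloadduct 13 (not isolated)
Conditions: N,N'-diisopropylcarbodiimide (DIC, 1.5 equiv), 4 Å MS, CH2Cl2, 0 °C to rt, then 40 °C; aq. NaHCO3 wash
Reagents that add atoms: none
Why: The carbodiimide activates the carboxyl group of 8, the amide oxygen closes the oxazolonium ring, and loss of the α-proton gives the mesoionic 1,3-oxazolium-5-olate 12, a cyclic azomethine ylide that is formed in the absence of any acyl donor and is trapped as it forms by the imine already present. Its enolate-like C4 (the alanine carbon with the methyl group) bonds to the sulfonyl-activated imine carbon of 11 and its C2 (the former amide carbon) to the sulfonamide nitrogen, so that the five-membered diaza ring closes by an intermolecular [3+2] cycloaddition, or in the stepwise limit by Mannich addition followed by attack of the nitrogen on the oxazolonium carbon, both leading to the bicyclic adduct 13. Cycloreversion of 13 expels CO2, and elimination of p-toluenesulfinic acid then aromatises the ring to the imidazole 14. The closest known reaction type is the 1,3-dipolar cycloaddition of münchnones, generated from N-acyl-N-alkyl amino acids with a carbodiimide or an anhydride, to N-sulfonyl aldimines, which gives imidazoles with this connectivity. No stereocentre remains, because the alanine centre is lost in 12 and the centres of 13 vanish on aromatisation. The step needs the methyl-bearing dipole carbon to bond to the imine carbon, which the match of the nucleophilic C4 with the electrophilic C=N carbon secures, and it needs reaction at C=N and not at C=C, which the sulfonyl activation of the imine and the donor dimethoxyphenyl group on the β-carbon secure.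

**Step 7**
Reactants: 14 4-{1-benzyl-4-[(E)-2-(3,4-dimethoxyphenyl)ethenyl]-5-methyl-1H-imidazol-2-yl}butyl acetate
Product: 16 O-acetylcypholophine (4-{4-[2-(3,4-dimethoxyphenyl)ethyl]-5-methyl-1H-imidazol-2-yl}butyl acetate), via saturated N-benzylimidazole 15 (not isolated)
Conditions: H2 (4 bar), Pd(OH)2/C, AcOH, rt then 60 °C; filter, neutralise with aq. NaHCO3
Reagents that add atoms: none
Why: Catalytic hydrogenation should saturate the styryl double bond first and then, with the imidazole protonated by the solvent, cleave the benzylic C–N bond (hydrogenolytic N-debenzylation), while acetic acid as solvent rules out transesterification of the acetate.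

**Compound list**
1 | δ-valerolactone (oxan-2-one) | O=C1CCCCO1 | starting material
2 | sodium 5-hydroxypentanoate | [Na+].[O-]C(=O)CCCCO | intermediate
3 | 5-acetoxypentanoic acid | CC(=O)OCCCCC(=O)O | intermediate
4 | 5-acetoxypentanoyl chloride | CC(=O)OCCCCC(=O)Cl | intermediate
5 | N-benzyl-L-alanine | C[C@H](NCc1ccccc1)C(=O)O | starting material
6 | trimethylsilyl N-benzyl-L-alaninate | C[C@H](NCc1ccccc1)C(=O)O[Si](C)(C)C | intermediate (not isolated)
7 | trimethylsilyl N-(5-acetoxypentanoyl)-N-benzyl-L-alaninate | C[C@H](N(Cc1ccccc1)C(=O)CCCCOC(C)=O)C(=O)O[Si](C)(C)C | intermediate (not isolated)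
8 | N-(5-acetoxypentanoyl)-N-benzyl-L-alanine | C[C@H](N(Cc1ccccc1)C(=O)CCCCOC(C)=O)C(=O)O | intermediate
9 | (E)-3,4-dimethoxycinnamaldehyde | COc1ccc(/C=C/C=O)cc1OC | starting material
10 | p-toluenesulfonamide | Cc1ccc(S(N)(=O)=O)cc1 | starting material
11 | N-[(1E,2E)-3-(3,4-dimethoxyphenyl)prop-2-en-1-ylidene]-4-methylbenzenesulfonamide | COc1ccc(/C=C/C=N/S(=O)(=O)c2ccc(C)cc2)cc1OC | intermediate
12 | 2-(4-acetoxybutyl)-3-benzyl-4-methyl-1,3-oxazol-3-ium-5-olate (münchnone) | CC(=O)OCCCCc1oc([O-])c(C)[n+]1Cc1ccccc1 | intermediate (not isolated)
13 | 4-{7-benzyl-5-[(E)-2-(3,4-dimethoxyphenyl)ethenyl]-4-methyl-6-(4-methylbenzenesulfonyl)-3-oxo-2-oxa-6,7-diazabicyclo[2.2.1]heptan-1-yl}butyl acetate (mixture of stereoisomers, all centres lost on aromatisation) | CC(=O)OCCCCC12OC(=O)C(C)(N1Cc1ccccc1)C(/C=C/c1ccc(OC)c(OC)c1)N2S(=O)(=O)c1ccc(C)cc1 | intermediate (not isolated)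
14 | 4-{1-benzyl-4-[(E)-2-(3,4-dimethoxyphenyl)ethenyl]-5-methyl-1H-imidazol-2-yl}butyl acetate | COc1ccc(/C=C/c2nc(CCCCOC(C)=O)n(Cc3ccccc3)c2C)cc1OC | intermediate
15 | 4-{1-benzyl-4-[2-(3,4-dimethoxyphenyl)ethyl]-5-methyl-1H-imidazol-2-yl}butyl acetate | COc1ccc(CCc2nc(CCCCOC(C)=O)n(Cc3ccccc3)c2C)cc1OC | intermediate (not isolated)
16 | O-acetylcypholophine, 4-{4-[2-(3,4-dimethoxyphenyl)ethyl]-5-methyl-1H-imidazol-2-yl}butyl acetate | COc1ccc(CCc2nc(CCCCOC(C)=O)[nH]c2C)cc1OC | target

**Step count**
Total: 7 steps. Longest linear sequence: 6 steps (steps 1, 2, 3, 4, 6, 7 from δ-valerolactone); step 5 is a one-step side branch.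

**Steps most likely to fail**

Step 6. The münchnone 12 carries only alkyl groups on both dipole carbons. It may dimerise, or its O-acylisourea precursor may rearrange to an N-acylurea, before the imine captures it. The dipole may also add in conjugate fashion or across the C=C bond of the azadiene, and the sulfinic acid set free may promote hydrolysis of the imine by traces of water. The fallback sets out from 8 and replaces the imine by an acyl donor. Commercial 3-(3,4-dimethoxyphenyl)propanoic acid would be dehydrated with DCC in CH2Cl2 to 3-(3,4-dimethoxyphenyl)propanoic anhydride F1. Heating 8 with an excess of F1, Et3N and catalytic DMAP (Dakin–West reaction: C-acylation of the same oxazolium-olate, then decarboxylation) should give the α-amido ketone 5-{benzyl[5-(3,4-dimethoxyphenyl)-3-oxopentan-2-yl]amino}-5-oxopentyl acetate F2. Heating F2 with NH4OAc in AcOH (cyclodehydration of an N-alkyl α-acylamino ketone with ammonia) should close the imidazole and give 15. The route is rejoined at 15, which is debenzylated under the conditions of step 7.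

Step 7. After the fast saturation of the alkene, hydrogenolysis of the N-benzyl bond of the electron-rich, catalyst-binding trialkylimidazole may stall. The fallback sets out from 15, obtained by stopping the hydrogenation after alkene uptake (Pd/C, H2, EtOAc, rt). Treatment with KOtBu in DMSO under O2 at rt (oxidative N-debenzylation of azoles through the benzylic carbanion and its hydroperoxide) followed by an aqueous quench, which completes saponification of the acetate, should give cypholophine F3. Acetyl chloride in AcOH, in which the imidazole is protonated so that only the primary alcohol is acylated, should then return to 16.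

Step 5. Condensation of the donor-substituted, vinylogously deactivated aldehyde may stay incomplete, and the imine may revert to its components by hydrolysis during isolation. The fallback sets out from 10 and forms the C=N bond without producing water. Refluxing 10 in SOCl2 should give N-sulfinyl-4-methylbenzenesulfonamide F4. F4 should react with aldehyde 9 in toluene with catalytic BF3·OEt2 (Kresze reaction: [2+2] addition across C=O and loss of SO2) to return to 11.

**Further compounds**
F1 | step 6 | 3-(3,4-dimethoxyphenyl)propanoic anhydride | COc1ccc(CCC(=O)OC(=O)CCc2ccc(OC)c(OC)c2)cc1OC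
F2 | step 6 | 5-{benzyl[5-(3,4-dimethoxyphenyl)-3-oxopentan-2-yl]amino}-5-oxopentyl acetate (racemic) | CC(N(Cc1ccccc1)C(=O)CCCCOC(C)=O)C(=O)CCc1ccc(OC)c(OC)c1
F3 | step 7 | cypholophine, 4-{4-[2-(3,4-dimethoxyphenyl)ethyl]-5-methyl-1H-imidazol-2-yl}butan-1-ol | COc1ccc(CCc2nc(CCCCO)[nH]c2C)cc1OC
F4 | step 5 | N-sulfinyl-4-methylbenzenesulfonamide | Cc1ccc(S(=O)(=O)N=S=O)cc1
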